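**Retrosynthetic overview**
Labels: ring B = B1 (spiro C), B2 (CH2), B3 and B4 (CHMe), B5 (CHOAc), B6/B7 (shared with trimethoxybenzene ring A, B7 bonded to B1); ring C = the 2,6-dimethoxycyclohexa-2,5-dienone. The strategy rests on the mirror symmetry of ring C. Its two MeO–C=CH arms on B1 are identical, so B1 is not a stereocentre and all chirality sits on B3, B4 and B5.
Target ⇒ acetate introduced with inversion at B5 (Mitsunobu) ⇒ B5 alcohol cis to the B4 methyl ⇒ B3 set by hydroxyl-directed hydrogenation of a B3-methylidene alcohol.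
That alcohol ⇒ cut B4–B5 (catalytic enantioselective intramolecular carbonyl-ene reaction) ⇒ achiral dienone with the formyl carbon B5 on B6 and the (E)-2-methylbut-2-enyl chain B2–B4 on B1.
Achiral dienone ⇒ ring C by [3+3] double aldol condensation of a 2-aryl-2-alkenylmalonaldehyde with 1,3-dimethoxyacetone. The malonaldehyde ⇒ malonate arylation (B1–B7) and allylation (B1–B2).
Ring order: A (purchased) → C (step 7) → B (step 9).

Key step: step 9

Assumption: the sense of induction of the phosphoramide on this new substrate class cannot be derived from precedent. The (R)-catalyst is written, and its (S)-enantiomer is used instead if the (R)-form favours the mirror image of the ene product.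

**Step 1**
Reactants: 1 2-bromo-3,4,5-trimethoxybenzaldehyde
Product: 2 2-(2-bromo-3,4,5-trimethoxyphenyl)-1,3-dioxolane
Conditions: HOCH2CH2OH, p-TsOH·H2O (cat.), toluene, reflux, Dean–Stark
Reagents that add atoms: ethylene glycol, OCCO
Why: Acid-catalysed acetalisation with azeotropic removal of water masks the formyl group (the later B5) against malonate enolates, LiAlH4 and amines.

**Step 2**
Reactants: 2 2-(2-bromo-3,4,5-trimethoxyphenyl)-1,3-dioxolane; 3 diethyl malonate
Product: 4 diethyl 2-[6-(1,3-dioxolan-2-yl)-2,3,4-trimethoxyphenyl]malonate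
Conditions: Pd(OAc)2 (cat.), P(t-Bu)3·HBF4 (cat.), K3PO4, toluene, 90 °C
Reagents that add atoms: none
Why: Palladium-catalysed enolate arylation of the Buchwald–Hartwig type, in which the bulky electron-rich phosphine gives monoligated zerovalent palladium that inserts into the hindered C–Br bond and speeds reductive elimination to the B1–B7 bond, while the product rests as its enolate and is not arylated twice.

**Step 3**
Reactants: 5 (E)-2-methylbut-2-en-1-ol
Product: 6 (E)-1-bromo-2-methylbut-2-ene
Conditions: PBr3, Et2O, −10 to 0 °C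
Reagents that add atoms: phosphorus tribromide, BrP(Br)Br
Why: Bromide displaces the phosphite ester of the primary allylic alcohol by SN2, and the low temperature keeps the E geometry and prevents allylic transposition.

**Step 4**
Reactants: 4 diethyl 2-[6-(1,3-dioxolan-2-yl)-2,3,4-trimethoxyphenyl]malonate; 6 (E)-1-bromo-2-methylbut-2-ene
Product: 8 diethyl 2-[6-(1,3-dioxolan-2-yl)-2,3,4-trimethoxyphenyl]-2-[(E)-2-methylbut-2-enyl]malonate, via sodium malonate enolate 7 (not isolated)
Conditions: NaH, DMF, 0 °C; then 6, 0 °C to rt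
Reagents that add atoms: none
Why: Malonic ester alkylation, in which the soft stabilised enolate attacks the unhindered primary allylic carbon by SN2, forms B1–B2, makes B1 quaternary and leaves the alkene geometry untouched.

**Step 5**
Reactants: 8 diethyl 2-[6-(1,3-dioxolan-2-yl)-2,3,4-trimethoxyphenyl]-2-[(E)-2-methylbut-2-enyl]malonate
Product: 9 2-[6-(1,3-dioxolan-2-yl)-2,3,4-trimethoxyphenyl]-2-[(E)-2-methylbut-2-enyl]propane-1,3-diol
Conditions: LiAlH4, THF, 0 °C to reflux; aq NaOH work-up
Reagents that add atoms: none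
Why: LiAlH4 reduces both esters of the 2,2-disubstituted malonate to the 1,3-diol, and the acetal, aryl ethers and isolated alkene are inert to hydride.

**Step 6**
Reactants: 9 2-[6-(1,3-dioxolan-2-yl)-2,3,4-trimethoxyphenyl]-2-[(E)-2-methylbut-2-enyl]propane-1,3-diol
Product: 10 2-[6-(1,3-dioxolan-2-yl)-2,3,4-trimethoxyphenyl]-2-[(E)-2-methylbut-2-enyl]malonaldehyde
Conditions: (COCl)2, DMSO, CH2Cl2, −78 °C; Et3N, −78 to 0 °C
Reagents that add atoms: none
Why: Swern oxidation takes both neopentyl alcohols to aldehydes that have no α-hydrogen, under cold, non-aqueous, non-nucleophilic conditions that avoid the hydroxide or alkoxide able to cleave a formyl group.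

**Step 7**
Reactants: 10 2-[6-(1,3-dioxolan-2-yl)-2,3,4-trimethoxyphenyl]-2-[(E)-2-methylbut-2-enyl]malonaldehyde; 11 1,3-dimethoxyacetone
Product: 13 4-[6-(1,3-dioxolan-2-yl)-2,3,4-trimethoxyphenyl]-2,6-dimethoxy-4-[(E)-2-methylbut-2-enyl]cyclohexa-2,5-dien-1-one, via cyclic bis-aldol 12 (not isolated)
Conditions: pyrrolidine (cat.), AcOH (cat.), 4 Å MS, CH2Cl2, 0 °C to rt
Reagents that add atoms: none
Why: [3+3] double aldol condensation, the reaction type by which malonaldehydes and ketones give phenols and phthalaldehyde and 11 give a benzotropone: enamine-mediated addition of both CH2(OMe) carbons of 11 to the two non-enolisable formyl groups closes ring C at the bis-aldol stage, so no particular enone geometry is needed, and the two dehydrations stop at the cross-conjugated dienone because B1 is quaternary.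

**Step 8**
Reactants: 13 4-[6-(1,3-dioxolan-2-yl)-2,3,4-trimethoxyphenyl]-2,6-dimethoxy-4-[(E)-2-methylbut-2-enyl]cyclohexa-2,5-dien-1-one
Product: 14 4-(6-formyl-2,3,4-trimethoxyphenyl)-2,6-dimethoxy-4-[(E)-2-methylbut-2-enyl]cyclohexa-2,5-dien-1-one (achiral)
Conditions: PPTS (cat.), THF/H2O, rt
Reagents that add atoms: water, O
Why: Acid-catalysed acetal hydrolysis, in which the p-methoxy-stabilised oxocarbenium ion lets a pyridinium-strength acid suffice, too weak to start a racemic ene closure, a dienone–phenol shift or hydrolysis of the ring C enol ethers.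

**Step 9**
Reactants: 14 4-(6-formyl-2,3,4-trimethoxyphenyl)-2,6-dimethoxy-4-[(E)-2-methylbut-2-enyl]cyclohexa-2,5-dien-1-one
Product: 15 (8S,9S)-9-hydroxy-2,3,3′,4,5′-pentamethoxy-8-methyl-7-methylidene-6,7,8,9-tetrahydrospiro[benzo[7]annulene-5,1′-cyclohexa-2′,5′-dien]-4′-one (B4 = S, B5 = S; B5-OH cis to B4-Me; C=CH2 on B3)
Conditions: (R)-3,3′-bis(2,4,6-triisopropylphenyl)-1,1′-binaphthyl-2,2′-diyl N-triflylphosphoramide (10 mol %), 4 Å MS, toluene, −40 °C
Reagents that add atoms: none
Why: Proposed new method: the chiral acid binds the formyl oxygen on B5, alkene carbon B4 attacks B5 while charge builds on tertiary B3, and a hydrogen of the B3 methyl passes to the oxygen within a six-membered array (O, B5, B4, B3, CH2, H), which gives the homoallylic alcohol and the methylidene on B3. The closest known reaction type is the catalytic asymmetric intramolecular carbonyl-ene cyclisation of olefinic aldehydes to five- and six-membered rings by chiral Brønsted or Lewis acids, together with the non-asymmetric Me2AlCl-promoted closure of the same topology (tether on the central ene carbon) to seven-membered 3-methylidenecycloalkanols; an aryl aldehyde, a seven-membered ring under asymmetric catalysis and a dienone spectator are new. Ring B closes 7-endo-trig at the alkene (B3 and B4 both end inside the ring, the carbonyl oxygen outside), and the six-membered alternative through B3 is disfavoured because it would place charge on secondary B4 and build a second quaternary carbon next to B1. B5 is set by the catalyst alone, which must tell apart the two enantiotopic faces of the aldehyde in an achiral substrate; B4 follows from the E alkene, because the short tether B6–B7–B1–B2 forces B6 to lie over B2 and the oxygen over the B3 methyl, so the B4 methyl (cis to the B3 methyl on the alkene) ends on the ring face of the new hydroxyl. The step needs activation of the aldehyde in preference to the ring C carbonyl and hydrogen transfer from the methyl rather than from B2: the first is helped by the alkene resting next to the formyl group and by the low temperature, which also shuts off Cope and retro-Claisen escape of the 4-allyl dienone, the second by B2 being locked in the tether away from the oxygen. A metal-free acid is chosen because the MeO–C–C(=O)–C–OMe array of ring C would sequester an oxophilic metal centre.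

**Step 10**
Reactants: 15 (8S,9S)-9-hydroxy-2,3,3′,4,5′-pentamethoxy-8-methyl-7-methylidene-6,7,8,9-tetrahydrospiro[benzo[7]annulene-5,1′-cyclohexa-2′,5′-dien]-4′-one
Product: 16 (7R,8S,9S)-9-hydroxy-2,3,3′,4,5′-pentamethoxy-7,8-dimethyl-6,7,8,9-tetrahydrospiro[benzo[7]annulene-5,1′-cyclohexa-2′,5′-dien]-4′-one (B3-Me trans to B4-Me and to B5-OH)
Conditions: [Ir(cod)(PCy3)(py)]PF6 (cat.), H2 (1 atm), CH2Cl2, 0 °C to rt
Reagents that add atoms: none
Why: Hydroxyl-directed homogeneous hydrogenation, in which the cationic iridium centre binds the B5 hydroxyl and the nearby 1,1-disubstituted alkene on the same ring face and delivers hydrogen there, so the new B3 methyl is pushed to the opposite face (B3 = R), while the two trisubstituted, methoxy-bearing C=C bonds of ring C next to the quaternary B1 should react far more slowly.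

**Step 11**
Reactants: 16 (7R,8S,9S)-9-hydroxy-2,3,3′,4,5′-pentamethoxy-7,8-dimethyl-6,7,8,9-tetrahydrospiro[benzo[7]annulene-5,1′-cyclohexa-2′,5′-dien]-4′-one
Product: 17 (7R,8S,9R)-2,3,3′,4,5′-pentamethoxy-7,8-dimethyl-4′-oxo-6,7,8,9-tetrahydrospiro[benzo[7]annulene-5,1′-cyclohexa-2′,5′-dien]-9-yl acetate (target)
Conditions: PPh3, DIAD, AcOH, THF, 0 °C to rt
Reagents that add atoms: acetic acid, CC(=O)O
Why: Mitsunobu reaction, in which acetate displaces the oxyphosphonium group at B5 by SN2 with inversion (S to R), and any leakage through the p-methoxybenzylic ion pair should be captured anti to the B4 methyl, which is the same outcome.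

**Compound list**
1 | 2-bromo-3,4,5-trimethoxybenzaldehyde | COc1cc(C=O)c(Br)c(OC)c1OC | starting material
2 | 2-(2-bromo-3,4,5-trimethoxyphenyl)-1,3-dioxolane | COc1cc(C2OCCO2)c(Br)c(OC)c1OC | intermediate
3 | diethyl malonate | CCOC(=O)CC(=O)OCC | starting material
4 | diethyl 2-[6-(1,3-dioxolan-2-yl)-2,3,4-trimethoxyphenyl]malonate | CCOC(=O)C(C(=O)OCC)c1c(C2OCCO2)cc(OC)c(OC)c1OC | intermediate
5 | (E)-2-methylbut-2-en-1-ol | C/C=C(\C)CO | starting material
6 | (E)-1-bromo-2-methylbut-2-ene | C/C=C(\C)CBr | intermediate
7 | sodium enolate of 4 (not isolated) | CCOC(=O)C(=C([O-])OCC)c1c(C2OCCO2)cc(OC)c(OC)c1OC.[Na+] | intermediate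
8 | diethyl 2-[6-(1,3-dioxolan-2-yl)-2,3,4-trimethoxyphenyl]-2-[(E)-2-methylbut-2-enyl]malonate | CCOC(=O)C(C/C(C)=C/C)(C(=O)OCC)c1c(C2OCCO2)cc(OC)c(OC)c1OC | intermediate
9 | 2-[6-(1,3-dioxolan-2-yl)-2,3,4-trimethoxyphenyl]-2-[(E)-2-methylbut-2-enyl]propane-1,3-diol | OCC(CO)(C/C(C)=C/C)c1c(C2OCCO2)cc(OC)c(OC)c1OC | intermediate
10 | 2-[6-(1,3-dioxolan-2-yl)-2,3,4-trimethoxyphenyl]-2-[(E)-2-methylbut-2-enyl]malonaldehyde | O=CC(C=O)(C/C(C)=C/C)c1c(C2OCCO2)cc(OC)c(OC)c1OC | intermediate
11 | 1,3-dimethoxyacetone | COCC(=O)COC | starting material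
12 | 4-[6-(1,3-dioxolan-2-yl)-2,3,4-trimethoxyphenyl]-3,5-dihydroxy-2,6-dimethoxy-4-[(E)-2-methylbut-2-enyl]cyclohexanone, mixture of diastereomers (not isolated) | COC1C(O)C(C/C(C)=C/C)(C(O)C(OC)C1=O)c1c(C2OCCO2)cc(OC)c(OC)c1OC | intermediate
13 | 4-[6-(1,3-dioxolan-2-yl)-2,3,4-trimethoxyphenyl]-2,6-dimethoxy-4-[(E)-2-methylbut-2-enyl]cyclohexa-2,5-dien-1-one | COC1=CC(C/C(C)=C/C)(C=C(OC)C1=O)c1c(C2OCCO2)cc(OC)c(OC)c1OC | intermediate
14 | 4-(6-formyl-2,3,4-trimethoxyphenyl)-2,6-dimethoxy-4-[(E)-2-methylbut-2-enyl]cyclohexa-2,5-dien-1-one | COC1=CC(C/C(C)=C/C)(C=C(OC)C1=O)c1c(C=O)cc(OC)c(OC)c1OC | intermediate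
15 | (8S,9S)-9-hydroxy-2,3,3′,4,5′-pentamethoxy-8-methyl-7-methylidene-6,7,8,9-tetrahydrospiro[benzo[7]annulene-5,1′-cyclohexa-2′,5′-dien]-4′-one | COC1=CC2(C=C(OC)C1=O)CC(=C)[C@H](C)[C@H](O)c1cc(OC)c(OC)c(OC)c12 | intermediate
16 | (7R,8S,9S)-9-hydroxy-2,3,3′,4,5′-pentamethoxy-7,8-dimethyl-6,7,8,9-tetrahydrospiro[benzo[7]annulene-5,1′-cyclohexa-2′,5′-dien]-4′-one | COC1=CC2(C=C(OC)C1=O)C[C@@H](C)[C@H](C)[C@H](O)c1cc(OC)c(OC)c(OC)c12 | intermediate
17 | (7R,8S,9R)-2,3,3′,4,5′-pentamethoxy-7,8-dimethyl-4′-oxo-6,7,8,9-tetrahydrospiro[benzo[7]annulene-5,1′-cyclohexa-2′,5′-dien]-9-yl acetate | COC1=CC2(C=C(OC)C1=O)C[C@@H](C)[C@H](C)[C@@H](OC(C)=O)c1cc(OC)c(OC)c(OC)c12 | target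

**Step count**
Total steps: 11. Longest linear sequence: 10 (steps 1, 2 and 4 to 11; step 3 is a one-step side branch).

**Steps most likely to fail**

Step 9 (key step).
- The acid may engage the more basic ring C carbonyl instead of the formyl group. That would open acid-induced migration or loss of the allylic chain.
- The electron-rich aryl aldehyde may not turn over at low temperature.
- Discrimination between the aldehyde faces may be poor.
- The new hydroxyl may add to ring C.

Fallback, from 14 back to 15: ring B is closed without asymmetric induction by Me2AlCl (excess, CH2Cl2, −78 °C). This is the established Lewis-acid-promoted carbonyl-ene closure of olefinic aldehydes to six- and seven-membered 3-methylidenecycloalkanols. The excess covers chelation by ring C, and the methylaluminium reagent scavenges protons. It should give the racemic cis alcohol F1. Esterification with (1S)-(−)-camphanic chloride (Et3N, DMAP, CH2Cl2) should give the camphanate of the (8S,9S) alcohol F2 and the camphanate of its enantiomer F3, which are separated by crystallisation or chromatography. Methanolysis of the camphanate F2 (K2CO3, MeOH, 0 °C) returns to the route at 15.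

Step 7.
- Amine- or base-induced loss of a formyl group (retro-Claisen cleavage) from the non-enolisable malonaldehyde may occur.
- The first aldol addition at a neopentyl aldehyde may be reversible and unfavourable.
- Dehydration may come before ring closure and give an enone whose geometry cannot cyclise.

Fallback, from 10 back to 13: the second C=C bond is made irreversibly by phosphonate chemistry. Lithiated diethyl (methoxymethyl)phosphonate (LDA, THF, −78 °C) is acylated with methyl methoxyacetate to give diethyl (1,3-dimethoxy-2-oxopropyl)phosphonate F4. After double deprotonation (NaH, then n-BuLi, THF, −78 °C) its remote CH(OMe) carbon adds to one formyl group of 10. On warming, the phosphonate carbanion closes ring C on the second formyl group by an intramolecular Horner–Wadsworth–Emmons reaction, in which the ring enforces the needed alkene geometry, to give the hydroxy enone F5. Mesylation (MsCl, Et3N, 0 °C) gives the mesylate F6. DBU in the same flask eliminates it to 13.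

Step 2.
- Slow enolate binding and reductive elimination at the doubly ortho-substituted arylpalladium may occur, with hydrodebromination taking over.

Fallback, from 2 back to 4: the B1–B7 bond is made by carbonyl addition instead of cross-coupling. Bromine–lithium exchange on 2 (n-BuLi, THF, −78 °C) gives the aryllithium F7. It adds to the very electrophilic central carbonyl of diethyl ketomalonate to give the lithium alkoxide F8. This is acetylated in the same flask (Ac2O) to the acetoxymalonate F9. Reductive removal of the α-acetoxy group with SmI2 (THF, t-BuOH, −78 °C to rt) gives 4.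

**Further compounds**
F1 | step 9 | racemic cis-9-hydroxy-8-methyl-7-methylidene spirodienone (15 and its enantiomer) | COC1=CC2(C=C(OC)C1=O)CC(=C)[C@H](C)[C@H](O)c1cc(OC)c(OC)c(OC)c12.COC1=CC2(C=C(OC)C1=O)CC(=C)[C@@H](C)[C@@H](O)c1cc(OC)c(OC)c(OC)c12
F2 | step 9 | (1S,4R)-camphanate of 15 | COC1=CC2(C=C(OC)C1=O)CC(=C)[C@H](C)[C@H](OC(=O)[C@@]34CC[C@@](C)(C(=O)O3)C4(C)C)c1cc(OC)c(OC)c(OC)c12
F3 | step 9 | (1S,4R)-camphanate of the enantiomer of 15 | COC1=CC2(C=C(OC)C1=O)CC(=C)[C@@H](C)[C@@H](OC(=O)[C@@]34CC[C@@](C)(C(=O)O3)C4(C)C)c1cc(OC)c(OC)c(OC)c12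
F4 | step 7 | diethyl (1,3-dimethoxy-2-oxopropyl)phosphonate | CCOP(=O)(OCC)C(OC)C(=O)COC
F5 | step 7 | 4-[6-(1,3-dioxolan-2-yl)-2,3,4-trimethoxyphenyl]-5-hydroxy-2,6-dimethoxy-4-[(E)-2-methylbut-2-enyl]cyclohex-2-en-1-one, mixture of diastereomers | COC1=CC(C/C(C)=C/C)(C(O)C(OC)C1=O)c1c(C2OCCO2)cc(OC)c(OC)c1OC
F6 | step 7 | methanesulfonate of F5 | COC1=CC(C/C(C)=C/C)(C(OS(C)(=O)=O)C(OC)C1=O)c1c(C2OCCO2)cc(OC)c(OC)c1OC
F7 | step 2 | [6-(1,3-dioxolan-2-yl)-2,3,4-trimethoxyphenyl]lithium | [Li]c1c(C2OCCO2)cc(OC)c(OC)c1OC
F8 | step 2 | lithium alkoxide of diethyl 2-aryl-2-hydroxymalonate | CCOC(=O)C([O-])(C(=O)OCC)c1c(C2OCCO2)cc(OC)c(OC)c1OC.[Li+]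
F9 | step 2 | diethyl 2-acetoxy-2-[6-(1,3-dioxolan-2-yl)-2,3,4-trimethoxyphenyl]malonate | CCOC(=O)C(OC(C)=O)(C(=O)OCC)c1c(C2OCCO2)cc(OC)c(OC)c1OC
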